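The rate constants were chosen freely; no experiment stands behind them.

I read this flask at 30 s, and I want to know beforehand what that reading will hold.

    starting material + partner → target (k1 = 26000 L mol⁻¹ s⁻¹)
    starting material + second substrate → cross product (k2 = 45000 L mol⁻¹ s⁻¹)
    solid reagent ⇌ partner, rate k3*(cs3 - [partner]) while solid is left; crystals form when [partner] > cs3 (cs3 = 0.22 mM, k3 = 12 s⁻¹)
    second substrate + partner → second product (k4 = 1.7 × 10⁵ L mol⁻¹ s⁻¹)

starting material 0.50 mM; second substrate 0.100 mM; solid reagent 0.750 mM; time 30 s

- solid reagent is a solid; its amount is given per volume of the solution
- at the start none of the solid reagent is in solution
- the reaction counts as stopped when no species that holds the starting material changes by six tenths of a point or more over the second half of the time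
- run time (flask): 30 s

- why nothing more happens at 30 s, or that something still does (for what has run out or reacted, a solid counts together with what of it has only dissolved) (it is still moving / all of the starting material has reacted / the partner has run out first / forward and back rates have come level)
- part of the starting material gone at 30 s
- the target standing at 30 s, as a percentage of the starting material charged
- the cross product standing at 30 s, as a percentage of the starting material charged

I follow fractions left, because a fraction left needs just a sum of pulls in its exponent. The second substrate feels two pulls. Step 2 pulls at 22.5 s⁻¹ while the starting material stands near its charge. Step 4 pulls through the partner, which starts at zero. Counted as a fraction of its solubility, the partner rises with slope 12 s⁻¹, but step 1 draws on it too. Setting aside the draw of step 4, it bends at a knee near 0.0400 s and levels at 0.480, a steady state. At that level its pull is 18.0 s⁻¹, weaker than step 2, so the two pulls do not cross while the starting material stands near its charge.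

The fraction of second substrate left therefore falls from one with slope 22.5 s⁻¹. Counting step 2 as the sole pull before the knee, it reaches 0.407 there, and what remains runs to zero, divided as the two pulls stand. I carry the cross share, the fraction of charged second substrate that ends as cross product 0.820.

Multiplied by the charge ratio, this puts cross product at 16.4 % of the starting material. At the level partner, the starting material has a half-life of 0.252 s, far shorter than the time. The solid charge also exceeds what both substrates can take. So I expect complete conversion, with target at 83.6 %.

The forecast says all of the starting material has reacted, with 100 % gone, target 85.7 % and cross product 14.3 %, reached by hand steps “with partner rising from zero while the second substrate is consumed”. My cross product is higher than its figure. The simulation gives all of the starting material has reacted, with 100 % gone, target 85.5 % and cross product 14.5 %.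

That reading makes the cross share of this flask 0.724, against my 0.820. In a neighbouring flask, charged with 0.17 mM of second substrate, neither pull in my reckoning contains that charge, so the share stays 0.820 and gives cross product at 27.9 %. The share read from this flask gives 24.6 %. The simulated neighbouring flask stands at target 75.7 % and cross product 24.3 %, a cross share of 0.716.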